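**Plan**

- Core numbering (hexahydronaphthalenyl ester): C1 (CHMe), C2 (ester carbinol), C3=C4, C4a, C5 (=CH), C6 (C=O), C7 (CHOH), C8, C8a (quaternary). Retrosynthesis: the C6 ketone comes from the carbinol; both double bonds of the diene C3=C4–C4a=C5 are then cut (C4a=C5 and C3=C4) to give an acyclic dienyne; further cuts are C6–C7, the ester C–O bond, C2–C3 and C1–C8a.
- Enabling feature: C4a=C5 (ring A) and C3=C4 (ring B) meet at the fusion carbon C4a, next to the all-carbon quaternary C8a. Such a cross-ring 1,3-diene is what an alkyne leaves behind in an ene–yne–ene metathesis relay. An ethynyl group on C8a (its carbons become C4a and C4), placed between a C5 vinyl group and a C3 olefin, should therefore close ring A and then ring B in one operation.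
- Forward order: the chain is built around C8a (C1–C8a by sigmatropic shift, C2–C3 by Grignard addition, esterification with the separately made side-chain acid, C6–C7 by allylboration); the relay metathesis then closes ring A (C4a=C5) and ring B (C3=C4); an allylic oxidation ends the route.
- Stereochemistry: C1 and C8a from an enantioselective chair Ireland–Claisen rearrangement; C2 by Felkin–Anh reduction; C7 by isopinocampheyl-controlled allylboration (C6 is transient); side-chain C6 from (R)-2-hydroxy-2-methylbutanoic acid.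

Key step: step 15

Remark: the sense of induction of the diazaborolidine controller in step 3 is assigned by analogy; the (S,S)-controller is taken to give the (2R,3R)-acid 7, and its antipode would be used if this substrate responded the other way.

**Route**

Step 1
Reactants: 1 (E)-3-methylpent-2-en-4-yn-1-ol
Product: 3 (E)-3-methyl-5-(trimethylsilyl)pent-2-en-4-yn-1-ol, via bis-silyl ether 2 (not isolated)
Conditions: n-BuLi (2.1 equiv), THF, −78 °C; Me3SiCl (2.2 equiv), −78 °C to rt; then 1 M HCl, rt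
Reagents that add atoms: chlorotrimethylsilane, C[Si](C)(C)Cl
Why: double deprotonation (O–H and alkyne C–H) and bis-silylation, after which the acidic work-up should cleave only the labile O–Si bond; the C-silyl group shields the alkyne from the bases and the borane used later.

Step 2
Reactants: 3 (E)-3-methyl-5-(trimethylsilyl)pent-2-en-4-yn-1-ol; 4 propanoyl chloride
Product: 5 (E)-3-methyl-5-(trimethylsilyl)pent-2-en-4-yn-1-yl propanoate
Conditions: Et3N, DMAP (5 mol %), CH2Cl2, 0 °C
Reagents that add atoms: none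
Why: standard DMAP-catalysed acylation of a primary allylic alcohol.

Step 3
Reactants: 5 (E)-3-methyl-5-(trimethylsilyl)pent-2-en-4-yn-1-yl propanoate
Product: 7 (2R,3R)-2,3-dimethyl-3-[(trimethylsilyl)ethynyl]pent-4-enoic acid, via boron enolate 6 (not isolated)
Conditions: (4S,5S)-2-bromo-1,3-bis{[3,5-bis(trifluoromethyl)phenyl]sulfonyl}-4,5-diphenyl-1,3,2-diazaborolidine (1.2 equiv, freshly made from the (S,S)-bis-sulfonamide and BBr3 in CH2Cl2), Et3N, toluene–hexane, −78 °C; then −20 °C to 4 °C, several days; aqueous work-up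
Reagents that add atoms: none
Why: enantioselective Ireland–Claisen rearrangement of a chiral boron ketene acetal: Et3N in the non-polar medium should give the enolate with methyl cis to the allyloxy oxygen, and the chair [3,3] shift with the (E)-olefin (alkynyl equatorial, both methyl groups axial) sets C1 and the quaternary C8a of the target in the required relative configuration, while the diazaborolidine selects the enantiotopic face.

Step 4
Reactants: 7 (2R,3R)-2,3-dimethyl-3-[(trimethylsilyl)ethynyl]pent-4-enoic acid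
Product: 9 (2R,3R)-N-methoxy-N,2,3-trimethyl-3-[(trimethylsilyl)ethynyl]pent-4-enamide, via acid chloride 8 (not isolated)
Conditions: (COCl)2, DMF (cat.), CH2Cl2, 0 °C to rt; concentrate; then MeNHOMe·HCl, pyridine, CH2Cl2, 0 °C
Reagents that add atoms: N,O-dimethylhydroxylamine hydrochloride, CNOC.Cl; oxalyl chloride, O=C(Cl)C(=O)Cl (chlorine of 8 only)
Why: acid chloride formation followed by N-acylation is the most reactive activation for this α-branched, β-quaternary acid, and the weak base pyridine at 0 °C should avoid ketene formation and so keep the α-stereocenter.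

Step 5
Reactants: 9 (2R,3R)-N-methoxy-N,2,3-trimethyl-3-[(trimethylsilyl)ethynyl]pent-4-enamide; 10 (2-methylprop-1-en-1-yl)magnesium bromide
Product: 11 (5R,6R)-2,5,6-trimethyl-6-[(trimethylsilyl)ethynyl]octa-2,7-dien-4-one
Conditions: THF, 0 °C to rt; sat. aq. NH4Cl
Reagents that add atoms: none
Why: Weinreb ketone synthesis, in which the chelated tetrahedral adduct prevents over-addition and the β,β-dimethyl substitution of the enone blocks conjugate addition of the released amine.

Step 6
Reactants: 11 (5R,6R)-2,5,6-trimethyl-6-[(trimethylsilyl)ethynyl]octa-2,7-dien-4-one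
Product: 12 (4S,5R,6R)-2,5,6-trimethyl-6-[(trimethylsilyl)ethynyl]octa-2,7-dien-4-ol
Conditions: NaBH4, CeCl3·7H2O, MeOH, −78 °C
Reagents that add atoms: none
Why: Luche 1,2-reduction under Felkin–Anh control: hydride should approach anti to the quaternary carbon and past the α-hydrogen, giving the (4S) alcohol with hydroxyl and methyl anti in the extended chain (cis on ring B later).

Step 7
Reactants: 13 (R)-2-hydroxy-2-methylbutanoic acid
Product: 14 (R)-2-methylbutane-1,2-diol
Conditions: LiAlH4, THF, 0 °C to reflux; H2O, 15% aq. NaOH, H2O; filtration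
Reagents that add atoms: none
Why: hydride reduction of the carboxylic acid, which does not touch the tertiary carbinol stereocenter.

Step 8
Reactants: 14 (R)-2-methylbutane-1,2-diol; 15 ethyl (E)-4-(diethoxyphosphoryl)but-2-enoate
Product: 17 ethyl (2E,4E,6R)-6-hydroxy-6-methylocta-2,4-dienoate, via hydroxy aldehyde 16 (not isolated)
Conditions: IBX, MeCN, 80 °C; filter; filtrate added to 15/LiN(SiMe3)2 (1.1:1.0), THF, −78 °C to 0 °C
Reagents that add atoms: none
Why: IBX should oxidise the primary hydroxyl of the 1,2-diol without glycol cleavage, and the vinylogous Horner–Wadsworth–Emmons reaction of the volatile aldehyde, used in solution, gives the (2E,4E)-dienoate through the usual trans-selective elimination.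

Step 9
Reactants: 17 ethyl (2E,4E,6R)-6-hydroxy-6-methylocta-2,4-dienoate
Product: 18 (2E,4E,6R)-6-hydroxy-6-methylocta-2,4-dienoic acid
Conditions: LiOH·H2O, THF/H2O (3:1), rt; then 1 M HCl to pH 4, 0 °C
Reagents that add atoms: lithium hydroxide, [Li+].[OH-]
Why: saponification of the ethyl ester, under which the tertiary alcohol and the diene geometry are stable.

Step 10
Reactants: 12 (4S,5R,6R)-2,5,6-trimethyl-6-[(trimethylsilyl)ethynyl]octa-2,7-dien-4-ol; 18 (2E,4E,6R)-6-hydroxy-6-methylocta-2,4-dienoic acid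
Product: 20 (4S,5R,6R)-2,5,6-trimethyl-6-[(trimethylsilyl)ethynyl]octa-2,7-dien-4-yl (2E,4E,6R)-6-hydroxy-6-methylocta-2,4-dienoate, via mixed anhydride 19 (not isolated)
Conditions: 2,4,6-trichlorobenzoyl chloride, Et3N, THF, rt; then 12, DMAP, toluene, rt to 40 °C
Reagents that add atoms: 2,4,6-trichlorobenzoyl chloride, O=C(Cl)c1c(Cl)cc(Cl)cc1Cl (aroyl group of 19 only)
Why: Yamaguchi esterification, in which DMAP attacks the dienoyl carbonyl of the hindered mixed anhydride and the acylpyridinium acylates the hindered secondary alcohol with retention at C2; the tertiary hydroxyl of 18 is too hindered to compete, and the ester doubles as the protecting group of the C2 oxygen.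

Step 11
Reactants: 20 (4S,5R,6R)-2,5,6-trimethyl-6-[(trimethylsilyl)ethynyl]octa-2,7-dien-4-yl (2E,4E,6R)-6-hydroxy-6-methylocta-2,4-dienoate
Product: 22 (4S,5R,6R)-8-hydroxy-2,5,6-trimethyl-6-[(trimethylsilyl)ethynyl]oct-2-en-4-yl (2E,4E,6R)-6-hydroxy-6-methylocta-2,4-dienoate, via alkylborane 21 (not isolated)
Conditions: 9-BBN (2.5 equiv), THF, 0 °C to rt; then 30% H2O2, aq. NaHCO3, 0 °C to rt
Reagents that add atoms: hydrogen peroxide, OO; 9-borabicyclo[3.3.1]nonane, B1C2CCCC1CCC2 (boron residue of 21 only)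
Why: anti-Markovnikov hydroboration–oxidation: 9-BBN should react with the monosubstituted vinyl group far faster than with the trisubstituted olefin, the silylated alkyne or the electron-poor dienoate, and the buffered peroxide spares the ester and the C–Si bond.

Step 12
Reactants: 22 (4S,5R,6R)-8-hydroxy-2,5,6-trimethyl-6-[(trimethylsilyl)ethynyl]oct-2-en-4-yl (2E,4E,6R)-6-hydroxy-6-methylocta-2,4-dienoate
Product: 23 (4S,5R,6R)-2,5,6-trimethyl-8-oxo-6-[(trimethylsilyl)ethynyl]oct-2-en-4-yl (2E,4E,6R)-6-hydroxy-6-methylocta-2,4-dienoate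
Conditions: Dess–Martin periodinane, NaHCO3, CH2Cl2, 0 °C to rt
Reagents that add atoms: none
Why: mild periodinane oxidation of the primary alcohol to the aldehyde; the tertiary hydroxyl cannot be oxidised and there is no α-stereocenter to epimerise.

Step 13
Reactants: 23 (4S,5R,6R)-2,5,6-trimethyl-8-oxo-6-[(trimethylsilyl)ethynyl]oct-2-en-4-yl (2E,4E,6R)-6-hydroxy-6-methylocta-2,4-dienoate; 24 4,4,5,5-tetramethyl-2-(propa-1,2-dien-1-yl)-1,3,2-dioxaborolane (allenylboronic acid pinacol ester)
Product: 26 (4S,5R,6R,8R,9S)-8,9-dihydroxy-2,5,6-trimethyl-6-[(trimethylsilyl)ethynyl]undeca-2,10-dien-4-yl (2E,4E,6R)-6-hydroxy-6-methylocta-2,4-dienoate, via boryl borinate 25 (not isolated)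
Conditions: (−)-diisopinocampheylborane [from (+)-α-pinene], 24, Et2O, 0 °C, 2 h; then 23, −78 °C; then 30% H2O2, aq. NaHCO3, THF, 0 °C to rt
Reagents that add atoms: hydrogen peroxide, OO; (−)-diisopinocampheylborane, C[C@H]1[C@H](B[C@@H]2C[C@@H]3C[C@H]([C@H]2C)C3(C)C)C[C@@H]2C[C@H]1C2(C)C (boron and terpene residues of 25 only)
Why: hydroboration of the allene should give the (E)-γ-borylallylborane, which adds to the aldehyde through a chair transition state on the si face set by the isopinocampheyl groups (C7 of the target, R), and oxidation of the allylic C–B bond with retention gives the anti-diol; the C6 configuration does not matter because C6 becomes the ketone.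

Step 14
Reactants: 26 (4S,5R,6R,8R,9S)-8,9-dihydroxy-2,5,6-trimethyl-6-[(trimethylsilyl)ethynyl]undeca-2,10-dien-4-yl (2E,4E,6R)-6-hydroxy-6-methylocta-2,4-dienoate
Product: 27 (4S,5R,6R,8R,9S)-6-ethynyl-8,9-dihydroxy-2,5,6-trimethylundeca-2,10-dien-4-yl (2E,4E,6R)-6-hydroxy-6-methylocta-2,4-dienoate
Conditions: Bu4NF, AcOH (1:1), THF, 0 °C
Reagents that add atoms: none
Why: fluoride-induced protodesilylation of the alkynylsilane, buffered with acetic acid so that the ester is not attacked.

Step 15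
Reactants: 27 (4S,5R,6R,8R,9S)-6-ethynyl-8,9-dihydroxy-2,5,6-trimethylundeca-2,10-dien-4-yl (2E,4E,6R)-6-hydroxy-6-methylocta-2,4-dienoate
Product: 28 (1R,2S,6S,7R,8aR)-6,7-dihydroxy-1,8a-dimethyl-1,2,6,7,8,8a-hexahydronaphthalen-2-yl (2E,4E,6R)-6-hydroxy-6-methylocta-2,4-dienoate
Conditions: RuCl2(=CHPh)(H2IMes)(PCy3) (second-generation Grubbs catalyst, 10 mol %), 1,4-benzoquinone (20 mol %), toluene (0.003 M), 60 °C, argon
Reagents that add atoms: none
Why: The ruthenium alkylidene should load onto the monosubstituted vinyl group (C5 end) and add in the exo mode to the ethynyl group on C8a through a metallacyclobutene, which forms the C4a–C5 bond and ring A (six-membered exo ring-closing enyne metathesis) and leaves a vinylcarbene on C4. This carbene then closes ring B on the trisubstituted olefin by six-membered ring-closing olefin metathesis, forming C3=C4 and expelling 2-methylpropene. The closest known reaction type is the tandem ring-closing metathesis of dienynes to fused bicyclic 1,3-dienes. No stereocenter is formed; C1, C2, C7 and C8a are spectators, and C6 is removed in the next step. The selectivity needed is the site of initiation, since a start at the other olefin would lead by five-membered exo closure to a 5–7 skeleton; the 2-methylprop-1-enyl group is too hindered to take up the catalyst yet can still end the relay, and the free allylic hydroxyl at C6 speeds loading at the vinyl group. Direct diene metathesis between the two olefins would give an eight-membered ring and should not compete; high dilution and the absence of ethylene keep the vinylcarbene on the intramolecular path, and benzoquinone suppresses ruthenium hydride isomerisation of the allylic alcohol.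

Step 16
Reactants: 28 (1R,2S,6S,7R,8aR)-6,7-dihydroxy-1,8a-dimethyl-1,2,6,7,8,8a-hexahydronaphthalen-2-yl (2E,4E,6R)-6-hydroxy-6-methylocta-2,4-dienoate
Product: 29 (1R,2S,7R,8aR)-7-hydroxy-1,8a-dimethyl-6-oxo-1,2,6,7,8,8a-hexahydronaphthalen-2-yl (2E,4E,6R)-6-hydroxy-6-methylocta-2,4-dienoate (CNP0260852.1)
Conditions: MnO2 (activated, 15 equiv), CH2Cl2, rt
Reagents that add atoms: none
Why: chemoselective oxidation of the dienylic C6 carbinol to the dienone; MnO2 should leave the saturated C7 hydroxyl and the tertiary side-chain hydroxyl alone, and the C7 hydroxyl already has the equatorial, thermodynamically preferred configuration.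

**Compound list**

1 | (E)-3-methylpent-2-en-4-yn-1-ol | C#C/C(C)=C/CO | starting material
2 | trimethyl{[(E)-3-methyl-5-(trimethylsilyl)pent-2-en-4-yn-1-yl]oxy}silane | C[Si](C)(C)OC/C=C(\C)C#C[Si](C)(C)C | intermediate (not isolated)
3 | (E)-3-methyl-5-(trimethylsilyl)pent-2-en-4-yn-1-ol | OC/C=C(\C)C#C[Si](C)(C)C | intermediate
4 | propanoyl chloride | CCC(=O)Cl | starting material
5 | (E)-3-methyl-5-(trimethylsilyl)pent-2-en-4-yn-1-yl propanoate | CCC(=O)OC/C=C(\C)C#C[Si](C)(C)C | intermediate
6 | boron ketene acetal of 5 on the (4S,5S)-diazaborolidine, methyl cis to the allyloxy oxygen | C/C=C(\OC/C=C(\C)C#C[Si](C)(C)C)OB1N(S(=O)(=O)c2cc(C(F)(F)F)cc(C(F)(F)F)c2)[C@@H](c2ccccc2)[C@H](c2ccccc2)N1S(=O)(=O)c1cc(C(F)(F)F)cc(C(F)(F)F)c1 | intermediate (not isolated)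
7 | (2R,3R)-2,3-dimethyl-3-[(trimethylsilyl)ethynyl]pent-4-enoic acid | C=C[C@](C#C[Si](C)(C)C)(C)[C@H](C(=O)O)C | intermediate
8 | (2R,3R)-2,3-dimethyl-3-[(trimethylsilyl)ethynyl]pent-4-enoyl chloride | C=C[C@](C#C[Si](C)(C)C)(C)[C@H](C(=O)Cl)C | intermediate (not isolated)
9 | (2R,3R)-N-methoxy-N,2,3-trimethyl-3-[(trimethylsilyl)ethynyl]pent-4-enamide | C=C[C@](C#C[Si](C)(C)C)(C)[C@H](C(=O)N(C)OC)C | intermediate
10 | (2-methylprop-1-en-1-yl)magnesium bromide | CC(C)=C[Mg]Br | starting material
11 | (5R,6R)-2,5,6-trimethyl-6-[(trimethylsilyl)ethynyl]octa-2,7-dien-4-one | C=C[C@](C#C[Si](C)(C)C)(C)[C@H](C(=O)C=C(C)C)C | intermediate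
12 | (4S,5R,6R)-2,5,6-trimethyl-6-[(trimethylsilyl)ethynyl]octa-2,7-dien-4-ol | C=C[C@](C#C[Si](C)(C)C)(C)[C@H]([C@@H](O)C=C(C)C)C | intermediate
13 | (R)-2-hydroxy-2-methylbutanoic acid | CC[C@@](C)(O)C(=O)O | starting material
14 | (R)-2-methylbutane-1,2-diol | CC[C@@](C)(O)CO | intermediate
15 | ethyl (E)-4-(diethoxyphosphoryl)but-2-enoate | CCOC(=O)/C=C/CP(=O)(OCC)OCC | starting material
16 | (R)-2-hydroxy-2-methylbutanal | CC[C@@](C)(O)C=O | intermediate (not isolated)
17 | ethyl (2E,4E,6R)-6-hydroxy-6-methylocta-2,4-dienoate | CC[C@@](C)(O)/C=C/C=C/C(=O)OCC | intermediate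
18 | (2E,4E,6R)-6-hydroxy-6-methylocta-2,4-dienoic acid | CC[C@@](C)(O)/C=C/C=C/C(=O)O | intermediate
19 | (2E,4E,6R)-6-hydroxy-6-methylocta-2,4-dienoic 2,4,6-trichlorobenzoic anhydride | CC[C@@](C)(O)/C=C/C=C/C(=O)OC(=O)c1c(Cl)cc(Cl)cc1Cl | intermediate (not isolated)
20 | (4S,5R,6R)-2,5,6-trimethyl-6-[(trimethylsilyl)ethynyl]octa-2,7-dien-4-yl (2E,4E,6R)-6-hydroxy-6-methylocta-2,4-dienoate | C=C[C@](C#C[Si](C)(C)C)(C)[C@H]([C@@H](OC(=O)/C=C/C=C/[C@](C)(O)CC)C=C(C)C)C | intermediate
21 | 8-(9-borabicyclo[3.3.1]nonan-9-yl) adduct of 20 | C(CB1C2CCCC1CCC2)[C@](C#C[Si](C)(C)C)(C)[C@H]([C@@H](OC(=O)/C=C/C=C/[C@](C)(O)CC)C=C(C)C)C | intermediate (not isolated)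
22 | (4S,5R,6R)-8-hydroxy-2,5,6-trimethyl-6-[(trimethylsilyl)ethynyl]oct-2-en-4-yl (2E,4E,6R)-6-hydroxy-6-methylocta-2,4-dienoate | OCC[C@](C#C[Si](C)(C)C)(C)[C@H]([C@@H](OC(=O)/C=C/C=C/[C@](C)(O)CC)C=C(C)C)C | intermediate
23 | (4S,5R,6R)-2,5,6-trimethyl-8-oxo-6-[(trimethylsilyl)ethynyl]oct-2-en-4-yl (2E,4E,6R)-6-hydroxy-6-methylocta-2,4-dienoate | O=CC[C@](C#C[Si](C)(C)C)(C)[C@H]([C@@H](OC(=O)/C=C/C=C/[C@](C)(O)CC)C=C(C)C)C | intermediate
24 | 4,4,5,5-tetramethyl-2-(propa-1,2-dien-1-yl)-1,3,2-dioxaborolane | C=C=CB1OC(C)(C)C(C)(C)O1 | starting material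
25 | allylboration adduct of 23: C8 O-diisopinocampheylborinate, C9 pinacolboryl (undecadienyl numbering) | C=C[C@H](B1OC(C)(C)C(C)(C)O1)[C@H](OB([C@@H]2C[C@@H]3C[C@H]([C@H]2C)C3(C)C)[C@@H]2C[C@@H]3C[C@H]([C@H]2C)C3(C)C)C[C@](C#C[Si](C)(C)C)(C)[C@H]([C@@H](OC(=O)/C=C/C=C/[C@](C)(O)CC)C=C(C)C)C | intermediate (not isolated)
26 | (4S,5R,6R,8R,9S)-8,9-dihydroxy-2,5,6-trimethyl-6-[(trimethylsilyl)ethynyl]undeca-2,10-dien-4-yl (2E,4E,6R)-6-hydroxy-6-methylocta-2,4-dienoate | C=C[C@H](O)[C@H](O)C[C@](C#C[Si](C)(C)C)(C)[C@H]([C@@H](OC(=O)/C=C/C=C/[C@](C)(O)CC)C=C(C)C)C | intermediate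
27 | (4S,5R,6R,8R,9S)-6-ethynyl-8,9-dihydroxy-2,5,6-trimethylundeca-2,10-dien-4-yl (2E,4E,6R)-6-hydroxy-6-methylocta-2,4-dienoate | C=C[C@H](O)[C@H](O)C[C@](C#C)(C)[C@H]([C@@H](OC(=O)/C=C/C=C/[C@](C)(O)CC)C=C(C)C)C | intermediate
28 | (1R,2S,6S,7R,8aR)-6,7-dihydroxy-1,8a-dimethyl-1,2,6,7,8,8a-hexahydronaphthalen-2-yl (2E,4E,6R)-6-hydroxy-6-methylocta-2,4-dienoate | CC[C@@](C)(O)/C=C/C=C/C(=O)O[C@H]1C=CC2=C[C@H](O)[C@H](O)C[C@]2(C)[C@H]1C | intermediate
29 | (1R,2S,7R,8aR)-7-hydroxy-1,8a-dimethyl-6-oxo-1,2,6,7,8,8a-hexahydronaphthalen-2-yl (2E,4E,6R)-6-hydroxy-6-methylocta-2,4-dienoate | CC[C@@](C)(O)/C=C/C=C/C(=O)O[C@H]1C=CC2=CC(=O)[C@H](O)C[C@]2(C)[C@H]1C | target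

**Step count and risks**

Total steps: 16. Longest linear sequence: 13 steps (1 to 29 through steps 1–6 and 10–16); the side-chain acid 18 takes 3 steps (7–9) and joins at step 10.

Steps most likely to fail:

1. Step 15. The relay may break between the two ring closures: the vinylcarbene on C4 faces a trisubstituted olefin and may be lost to intermolecular cross-metathesis, or the catalyst may die on the free allylic alcohol (isomerisation to a ketone) before ring B closes. Fallback, setting out from 27 and coming back at 28: the two closures are run as separate operations. Ring-closing enyne metathesis under ethylene (1 atm; second-generation Grubbs catalyst, CH2Cl2, rt), in which ethylene caps the vinylcarbene, should give the monocyclic triene (4S,5R)-5-[(1R,4S,5R)-2-ethenyl-4,5-dihydroxy-1-methylcyclohex-2-en-1-yl]-2-methylhex-2-en-4-yl (2E,4E,6R)-6-hydroxy-6-methylocta-2,4-dienoate F1. F1 is isolated and then closed to 28 in a separate diene ring-closing metathesis with the phosphine-free catalyst RuCl2(=CH-C6H4-2-OiPr)(H2IMes) in toluene at 80 °C, with loss of 2-methylpropene.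

2. Step 3. Enantiofacial discrimination may be low, the [3,3] shift may stall at the fully substituted olefin terminus, or the enolate geometry may erode during the long reaction time. Fallback, setting out from 5 and coming back at 7: a classical Ireland–Claisen rearrangement followed by resolution. LiN(iPr)2 in THF at −78 °C and Me3SiCl/Et3N should give the (E)-ketene silyl acetal {[(1E)-1-{[(2E)-3-methyl-5-(trimethylsilyl)pent-2-en-4-yn-1-yl]oxy}prop-1-en-1-yl]oxy}trimethylsilane F2. Warming to rt rearranges it through the same chair to racemic trimethylsilyl (2R*,3R*)-2,3-dimethyl-3-[(trimethylsilyl)ethynyl]pent-4-enoate F3. Dilute HCl gives racemic (2R*,3R*)-2,3-dimethyl-3-[(trimethylsilyl)ethynyl]pent-4-enoic acid F4. Fractional crystallisation with 1-phenylethylamine (whichever antipode gives the less soluble salt of the wanted acid) gives 1-phenylethylammonium (2R,3R)-2,3-dimethyl-3-[(trimethylsilyl)ethynyl]pent-4-enoate F5, and 1 M HCl returns 7. Half of the material is lost with the other enantiomer.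

3. Step 11. The borane may lose chemoselectivity (attack on the dienoate or the silylalkyne, sluggish reaction at the vinyl group on the quaternary carbon). Fallback, setting out from 12 and coming back at 22: the hydroboration is moved ahead of the esterification. 9-BBN in THF followed by H2O2/aq. NaHCO3 on 12 should give (3R,4R,5S)-3,4,7-trimethyl-3-[(trimethylsilyl)ethynyl]oct-6-ene-1,5-diol F6. Selective silylation of the primary hydroxyl (tBuMe2SiCl, imidazole, CH2Cl2, 0 °C) gives (4S,5R,6R)-8-[(tert-butyldimethylsilyl)oxy]-2,5,6-trimethyl-6-[(trimethylsilyl)ethynyl]oct-2-en-4-ol F7. Yamaguchi esterification with 18, as in step 10, gives (4S,5R,6R)-8-[(tert-butyldimethylsilyl)oxy]-2,5,6-trimethyl-6-[(trimethylsilyl)ethynyl]oct-2-en-4-yl (2E,4E,6R)-6-hydroxy-6-methylocta-2,4-dienoate F8, and HF·pyridine in THF/pyridine at 0 °C frees the primary alcohol 22.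

**Further compounds**

F1 | step 15 | (4S,5R)-5-[(1R,4S,5R)-2-ethenyl-4,5-dihydroxy-1-methylcyclohex-2-en-1-yl]-2-methylhex-2-en-4-yl (2E,4E,6R)-6-hydroxy-6-methylocta-2,4-dienoate | C=CC1=C[C@H](O)[C@H](O)C[C@]1(C)[C@H]([C@@H](OC(=O)/C=C/C=C/[C@](C)(O)CC)C=C(C)C)C
F2 | step 3 | {[(1E)-1-{[(2E)-3-methyl-5-(trimethylsilyl)pent-2-en-4-yn-1-yl]oxy}prop-1-en-1-yl]oxy}trimethylsilane | C/C=C(\OC/C=C(\C)C#C[Si](C)(C)C)O[Si](C)(C)C
F3 | step 3 | racemic trimethylsilyl (2R*,3R*)-2,3-dimethyl-3-[(trimethylsilyl)ethynyl]pent-4-enoate | C=C[C@](C#C[Si](C)(C)C)(C)[C@H](C(=O)O[Si](C)(C)C)C.C=C[C@@](C#C[Si](C)(C)C)(C)[C@@H](C(=O)O[Si](C)(C)C)C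
F4 | step 3 | racemic (2R*,3R*)-2,3-dimethyl-3-[(trimethylsilyl)ethynyl]pent-4-enoic acid | C=C[C@](C#C[Si](C)(C)C)(C)[C@H](C(=O)O)C.C=C[C@@](C#C[Si](C)(C)C)(C)[C@@H](C(=O)O)C
F5 | step 3 | 1-phenylethylammonium (2R,3R)-2,3-dimethyl-3-[(trimethylsilyl)ethynyl]pent-4-enoate (configuration of the amine not encoded in the SMILES) | C=C[C@](C#C[Si](C)(C)C)(C)[C@H](C(=O)[O-])C.CC([NH3+])c1ccccc1
F6 | step 11 | (3R,4R,5S)-3,4,7-trimethyl-3-[(trimethylsilyl)ethynyl]oct-6-ene-1,5-diol | OCC[C@](C#C[Si](C)(C)C)(C)[C@H]([C@@H](O)C=C(C)C)C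
F7 | step 11 | (4S,5R,6R)-8-[(tert-butyldimethylsilyl)oxy]-2,5,6-trimethyl-6-[(trimethylsilyl)ethynyl]oct-2-en-4-ol | CC(C)(C)[Si](C)(C)OCC[C@](C#C[Si](C)(C)C)(C)[C@H]([C@@H](O)C=C(C)C)C
F8 | step 11 | (4S,5R,6R)-8-[(tert-butyldimethylsilyl)oxy]-2,5,6-trimethyl-6-[(trimethylsilyl)ethynyl]oct-2-en-4-yl (2E,4E,6R)-6-hydroxy-6-methylocta-2,4-dienoate | CC(C)(C)[Si](C)(C)OCC[C@](C#C[Si](C)(C)C)(C)[C@H]([C@@H](OC(=O)/C=C/C=C/[C@](C)(O)CC)C=C(C)C)C
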